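## Structural features

The target is an achiral flavonol: a 3-hydroxychromen-4-one (rings A and C fused along C4a–C8a) carrying ring B, a 3-hydroxy-4-methoxyphenyl group, on C2. Ring A is fully substituted, with a hydroxyl on C5, 3-methylbut-2-enyl (prenyl) groups on C6 and C8, a methoxy group on C7, and C4a and C8a shared with ring C. There is no stereocentre, so no stereocentres adjoin; the only stereochemical element met on the way is the geometry of one transient double bond. The fragile parts are the two trisubstituted prenyl alkenes, which add a neighbouring phenol under strong acid (chroman formation) and exclude hydrogenolysis, epoxidising oxidants and quinone oxidants, and the electron-rich enol and phenol array of the flavonol. The real difficulty is ring A: a phloroglucinol nucleus in which only the C7 oxygen is methylated, both remaining ring positions carry prenyl groups, and the acyl carbon sits between the other two oxygens. Direct C-prenylation and selective O-methylation of an acylphloroglucinol are both poorly selective. Until ring C is closed, ring A has a local mirror plane through C4a and C7, so C5/C8a and C6/C8 are pairwise equivalent. The key step uses this pattern: a 4-methoxy-2-pyrone already holds the C7 methoxy group (pyrone C4), both prenyl groups (pyrone C3 and C5) and the C5 and C8a oxygens (lactone carbonyl and ring oxygen), and a 2-oxoalkyl chain on pyrone C6 supplies C4a, C4 and C3 with its oxygen.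

## Logic of the disconnections

**21 to 19 (through 20).** The first cut opens ring C at O1–C2 and removes the two methoxymethyl acetals. A 2-hydroxyaryl 1,3-diketone closes to a chromen-4-one by hemiketal formation and loss of water, and the same acid frees both hydroxyls, so one operation finishes the molecule. The gain is that ring C disappears and C3 already carries its oxygen, so no oxidation is needed after ring closure. The demand is an acid dilute enough to spare the prenyl groups. Because the two phenols of 19 are equivalent, either may close.

**19 to 18.** The C2–C3 bond, between the oxygen-bearing methine and the aroyl carbonyl, is cut and the aroyl group is returned to a phenol oxygen. This is the retro form of an intramolecular O-to-C acyl transfer. The gain is that the carbon–carbon bond is made inside one molecule, so no free acylating agent meets a polyfunctional enolate. The demand is enolisation of the methylene next to the acetal oxygen by a non-nucleophilic base, and protecting groups that tolerate that base.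

**18 to 14 and 17.** The aryl ester C–O bond is cut. This joins the ring A unit, which already carries C4 and C3, to the ring B acid in a convergent way. The demand is mono-acylation. It is met because the two phenols of 14 are identical and the remaining one is held in a hydrogen bond to the ketone between a prenyl group and the new ester.

**17 to 15 (through 16).** The aryl acetal is removed. The ring B phenol is masked because it would otherwise compete in the esterification and consume base in the acyl transfer. The demand is a group that survives amide base and leaves with the C3 acetal in the last step.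

**14 to 12 (through 13).** The C4a–C5 bond of ring A is cut and the C5 carbon is reconnected to the C8a oxygen as a lactone. This trades a hexasubstituted benzene for a pyrone whose substituents are placed by ordinary enolate chemistry. It fixes the methyl ether on C7 without any selective methylation. The demand is that the opened chain closes by Claisen and not by aldol condensation, which the precursor is designed to ensure.

**12 to 8 and 11.** The bond between the side-chain methylene (future C4a) and the ketone carbon (future C4) is cut. The methyl group on pyrone C6 is the vinylogous α-position of the lactone and can be metalated, so the two-carbon unit with its oxygen enters as an acyl donor. The demand is clean mono-acylation although the product is more acidic than the starting pyrone. An N-methoxy-N-methylamide answers this.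

**11 to 10 to 9.** The amide C–N bond and then the acetal O–C bond are cut, back to a commercial hydroxy ester. The only demand is that the acetal survives the magnesium amide.

**8 to 7, and 7 to 5 and 6.** The O–CH3 bond is cut, then the bond between pyrone C3 and its prenyl group (the future C6 prenyl group). C3 of 5 is the only free nucleophilic carbon of a highly acidic enol. The demands are C- over O-alkylation and attack at the unsubstituted allyl terminus, then methylation on the C4 oxygen and not on the lactone carbonyl oxygen.

**5 to 3 (through 4), and 3 to 1 and 2.** The lactone C–O bond and the bond between pyrone C2 and C3 are cut, giving a diketone and a one-carbon electrophile at the carboxyl oxidation level. The prenyl group on the central carbon of the diketone (the future C8 prenyl group) is then removed. This reduces ring A to two commodity chemicals. The demands are carboxylation at the terminal carbon of the dianion and a lactonisation free of strong acid.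

## Other disconnections considered

**Alternative 1:** The cut is the C3–C4 bond of ring C. The forward step would treat the dialdehyde 4-methoxy-2-(methoxymethoxy)-6-[1-[4-methoxy-3-(methoxymethoxy)phenyl]-2-oxoethoxy]-3,5-bis(3-methylbut-2-enyl)benzaldehyde (A1) with a thiazolium-derived carbene and triethylamine. The carbene would add to the aryl aldehyde, and the resulting acyl anion equivalent would attack the aliphatic aldehyde in an intramolecular crossed benzoin reaction. The product would be the 3-hydroxychroman-4-one 3-hydroxy-7-methoxy-5-(methoxymethoxy)-2-[4-methoxy-3-(methoxymethoxy)phenyl]-6,8-bis(3-methylbut-2-enyl)chroman-4-one (A2).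

- In its favour: the closure is organocatalytic and nearly neutral, it places the C3 oxygen directly, and it exposes the prenyl groups to neither strong base nor acid. On the mildness of ring C closure it is better than the acid cyclodehydration of the chosen plan.
- Against it: A1 contains an enolisable α-aryl-α-aryloxy aldehyde that can lose its phenoxide by β-elimination or be diverted into redox esterification if the carbene adds to the wrong aldehyde. Its assembly needs O-alkylation of a phenol flanked by two ortho substituents with a secondary benzylic electrophile. A2 is at the dihydroflavonol oxidation level, so a dehydrogenation must follow in the presence of prenyl groups and electron-rich phenols, and two stereocentres are made only to be destroyed.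
- Comparison: structurally, it leaves the hexasubstituted ring A to be made separately and forces the C5 and C8a oxygens to be differentiated, which the chosen plan avoids through symmetry. Mechanistically it is an umpolung addition against a Claisen condensation, and both are ring closures of comparable reliability. In step economy it is clearly longer.

**Alternative 2:** The cuts are C8a–C8 and C6–C7 of ring A. The forward step would heat 3-isopropoxy-2-(3-methylbut-2-enyl)cyclobut-2-en-1-one (A3) with 1-methoxy-5-methylhex-4-en-1-yne (A4). A3 would open to a vinylketene and undergo regioselective [2+2] addition to the ynol ether. The vinylcyclobutenone would open, close by six-electron electrocyclisation and tautomerise to 5-isopropoxy-3-methoxy-2,4-bis(3-methylbut-2-enyl)phenol (A5).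

- In its favour: the regiochemistry is dictated by ketene and ynol ether polarity, the conditions are thermal and neutral, and C6, C7 and C8 arrive with their substituents in one step. On regiocontrol of ring A it is at least the equal of the chosen plan, since no Claisen-versus-aldol choice arises.
- Against it: A3 and A4 each need several steps, and A4 is a volatile, hydrolytically sensitive alkoxyalkyne. A5 lacks the acyl carbon on C4a, so a C-acylation between two oxygens is still required next to acid-sensitive prenyl groups. The isopropyl ether must finally be cleaved with a boron or aluminium halide, which threatens the prenyl groups.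
- Comparison: structurally it differentiates the C5 and C8a oxygens, which is unnecessary for this locally symmetric ring. Mechanistically it is a pericyclic cascade against an ionic condensation. In step economy it is worse, because the chosen key step delivers ring A already acylated with C4 and C3.

**Alternative 3:** The cuts are C4a–C4, C4–C3 and O1–C2. The forward step would combine 2-iodo-5-methoxy-4,6-bis(3-methylbut-2-enyl)benzene-1,3-diol (A6), carbon monoxide and 4-ethynyl-1-methoxy-2-(methoxymethoxy)benzene (A7) under PdCl2(PPh3)2 and diethylamine. The sequence would be oxidative addition of zerovalent palladium (formed from the divalent palladium precatalyst) into the C–I bond, CO insertion, coupling to an ynone, and amine-assisted 6-endo closure. The product would be 5-hydroxy-7-methoxy-2-[4-methoxy-3-(methoxymethoxy)phenyl]-6,8-bis(3-methylbut-2-enyl)chromen-4-one (A8).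

- In its favour: it is the most convergent of all, using three components in one step, and it uses the same local symmetry of ring A. A7 is easily reached and no acid is needed. For the construction of ring C alone its step economy is better than the three steps of the chosen plan.
- Against it: A8 has no C3 hydroxyl, so an oxidation at C3 would have to be carried out late beside two prenyl alkenes and a free phenol. A6 is a very electron-rich iodide with two ortho substituents, prone to slow oxidative addition and protodeiodination, and its preparation needs iodination in the presence of prenyl alkenes. Closure to the aurone and non-carbonylative coupling compete.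
- Comparison: structurally it leaves the selective prenylation and methylation of ring A unsolved. Mechanistically it relies on a palladium cascade with several branching points, where the chosen plan uses two well-separated condensations. Overall step economy is not better once ring A and the C3 oxidation are counted.

Key step: step 8

Remark on the chemistry: the target has no stereocentre; prenyl means 3-methylbut-2-enyl throughout; Mg(OMe)2 is taken to be freshly prepared from magnesium and methanol. In the ring transformation, pyrone C2, C3, C4, C5, C6 and the side-chain methylene become C5, C6, C7, C8, C8a and C4a of the flavonol.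

## Route

Step 1
Reactants: 1 pentane-2,4-dione; 2 1-bromo-3-methylbut-2-ene
Product: 3 3-(3-methylbut-2-enyl)pentane-2,4-dione
Conditions: K2CO3, acetone, reflux (1 in excess)
Reagents that add atoms: none
Why: C-alkylation of the diketone enolate with an allylic bromide (SN2); the weak base and an excess of 1 should keep double alkylation and O-alkylation low.

Step 2
Reactants: 3 3-(3-methylbut-2-enyl)pentane-2,4-dione
Product: 5 4-hydroxy-6-methyl-5-(3-methylbut-2-enyl)pyran-2-one, via 3,5-dioxo-4-(3-methylbut-2-enyl)hexanoic acid 4 (not isolated)
Conditions: LiN(i-Pr)2 (2.3 equiv), THF, −78 → 0 °C; CO2, −78 °C; cold 1 M HCl; then CDI, THF, rt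
Reagents that add atoms: carbon dioxide, O=C=O
Why: Dianion chemistry of a β-diketone: the less stabilised terminal carbanion is the more nucleophilic site and is carboxylated; the crude 3,5-dioxo acid is closed through its acyl imidazolide by the C5 enol oxygen (lactonisation to the 4-hydroxy-2-pyrone) without strong acid, so the prenyl group is not at risk.

Step 3
Reactants: 5 4-hydroxy-6-methyl-5-(3-methylbut-2-enyl)pyran-2-one; 6 3-methylbut-2-enyl acetate
Product: 7 4-hydroxy-6-methyl-3,5-bis(3-methylbut-2-enyl)pyran-2-one
Conditions: Pd(PPh3)4 (5 mol %), DBU, THF, 60 °C
Reagents that add atoms: none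
Why: Tsuji–Trost allylation of a highly acidic enol at its only free nucleophilic carbon (C3); zerovalent palladium ionises 6 to the 1,1-dimethylallyl complex, which a soft, hindered carbon nucleophile should attack at the unsubstituted terminus to give the linear prenyl group, and any O-prenyl ether, being a vinylogous ester, should re-ionise and be funnelled to the C-alkylated product.

Step 4
Reactants: 7 4-hydroxy-6-methyl-3,5-bis(3-methylbut-2-enyl)pyran-2-one
Product: 8 4-methoxy-6-methyl-3,5-bis(3-methylbut-2-enyl)pyran-2-one
Conditions: Me2SO4, K2CO3, acetone, reflux
Reagents that add atoms: dimethyl sulfate, COS(=O)(=O)OC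
Why: O-methylation of the vinylogous acid; carbonate with dimethyl sulfate in acetone is the standard way from 4-hydroxy-2-pyrones to 4-methoxy-2-pyrones, and the 2-methoxy-4-pyrone isomer is expected only as a minor, separable by-product.

Step 5
Reactants: 9 methyl glycolate
Product: 10 methyl 2-(methoxymethoxy)acetate
Conditions: MOMCl, i-Pr2NEt, CH2Cl2, 0 °C → rt
Reagents that add atoms: chloromethyl methyl ether, COCCl
Why: Acetal protection of a primary alcohol by alkylation with an α-chloro ether under amine base; the ester is untouched.

Step 6
Reactants: 10 methyl 2-(methoxymethoxy)acetate
Product: 11 N-methoxy-2-(methoxymethoxy)-N-methylacetamide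
Conditions: MeNH(OMe)·HCl, i-PrMgCl, THF, −20 → 0 °C
Reagents that add atoms: N,O-dimethylhydroxylamine hydrochloride, CNOC.Cl
Why: Aminolysis of the ester by the chloromagnesium amide of N,O-dimethylhydroxylamine (Weinreb amide formation); the acetal is stable to the Grignard base at low temperature.

Step 7
Reactants: 8 4-methoxy-6-methyl-3,5-bis(3-methylbut-2-enyl)pyran-2-one; 11 N-methoxy-2-(methoxymethoxy)-N-methylacetamide
Product: 12 4-methoxy-6-[3-(methoxymethoxy)-2-oxopropyl]-3,5-bis(3-methylbut-2-enyl)pyran-2-one
Conditions: LiN(i-Pr)2 (1.1 equiv), THF, −78 °C; then 11, −78 → −30 °C; aq. NH4Cl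
Reagents that add atoms: none
Why: Vinylogous deprotonation of the 6-methyl group (C3 is blocked and the prenyl methylenes are far less acidic) gives a dienolate that reacts at the exocyclic carbon; acylation with the Weinreb amide stops at the chelated tetrahedral adduct, so the acidic ketone is released only on quench and neither consumes base nor adds a second time.

Step 8
Reactants: 12 4-methoxy-6-[3-(methoxymethoxy)-2-oxopropyl]-3,5-bis(3-methylbut-2-enyl)pyran-2-one
Product: 14 1-[2,6-dihydroxy-4-methoxy-3,5-bis(3-methylbut-2-enyl)phenyl]-2-(methoxymethoxy)ethanone, via ring-opened methyl ester 13 (not isolated)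
Conditions: Mg(OMe)2 (4 equiv), MeOH, reflux; cold 1 M HCl to pH 4
Reagents that add atoms: magnesium methoxide, [Mg+2].C[O-].C[O-] (supplies the ester methoxy group of 13; this group is expelled again on closure, so 14 keeps no reagent atoms)
Why: Methoxide from Mg(OMe)2 adds to the lactone carbonyl of 12 and the ring opens to the methyl ester 13, in which the former ring double bond keeps the ester carbon and the C4 chain on the same side. The side-chain methylene of 13 now lies between two ketones; its magnesium-chelated carbanion (future C4a) attacks the ester carbonyl (future C5) in a 6-exo-trig Claisen closure of the Dieckmann type, methoxide leaves and two enolisations give the benzene ring. The closest known reaction type is the base-induced rearrangement of 6-(2-oxoalkyl)-4-methoxy-2-pyrones and of open-chain 3,5,7-tricarbonyl esters to acylphloroglucinols, the laboratory counterpart of the polyketide Claisen cyclisation. The lactone carbonyl oxygen becomes the C5 hydroxyl, the ring oxygen the C8a hydroxyl and the pyrone methoxy group the C7 methoxy group, so no hydroxyl has to be methylated selectively. No stereocentre is created: the C4 centre of 13 is racemic and disappears on aromatisation. The selectivity needed is Claisen over aldol closure; the prenyl group on pyrone C3 would make that carbon quaternary in any aldol adduct, which therefore cannot dehydrate to an arene and should revert, while the divalent magnesium ion holds the diketonate next to the ester and shields the β-diketone from retro-Claisen cleavage. The acetal and the prenyl groups are inert to methoxide.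

Step 9
Reactants: 15 3-hydroxy-4-methoxybenzoic acid (isovanillic acid)
Product: 17 4-methoxy-3-(methoxymethoxy)benzoic acid, via methoxymethyl ester 16 (not isolated)
Conditions: MOMCl (2.5 equiv), i-Pr2NEt, CH2Cl2, 0 °C → rt; then LiOH, THF–MeOH–H2O, rt; 1 M HCl to pH 3, 0 °C
Reagents that add atoms: chloromethyl methyl ether, COCCl; lithium hydroxide, [Li+].[OH-]
Why: Exhaustive alkylation of phenol and carboxylate with the chloro ether, then saponification of the acylal-type ester only; the aryl acetal is stable to hydroxide and to brief cold acidification.

Step 10
Reactants: 14 1-[2,6-dihydroxy-4-methoxy-3,5-bis(3-methylbut-2-enyl)phenyl]-2-(methoxymethoxy)ethanone; 17 4-methoxy-3-(methoxymethoxy)benzoic acid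
Product: 18 [3-hydroxy-5-methoxy-2-[2-(methoxymethoxy)acetyl]-4,6-bis(3-methylbut-2-enyl)phenyl] 4-methoxy-3-(methoxymethoxy)benzoate
Conditions: EDC·HCl (1.2 equiv), DMAP (cat.), CH2Cl2, 0 °C → rt
Reagents that add atoms: none
Why: Steglich esterification of a phenol; the two phenols of 14 are equivalent by symmetry, so one mono-ester results, and the remaining hydroxyl, chelated to the ketone and flanked by a prenyl group and the new ester, should acylate much more slowly.

Step 11
Reactants: 18 [3-hydroxy-5-methoxy-2-[2-(methoxymethoxy)acetyl]-4,6-bis(3-methylbut-2-enyl)phenyl] 4-methoxy-3-(methoxymethoxy)benzoate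
Product: 19 1-[2,6-dihydroxy-4-methoxy-3,5-bis(3-methylbut-2-enyl)phenyl]-3-[4-methoxy-3-(methoxymethoxy)phenyl]-2-(methoxymethoxy)propane-1,3-dione
Conditions: LiN(SiMe3)2 (3.5 equiv), THF, −78 → −10 °C; AcOH
Reagents that add atoms: none
Why: Baker–Venkataraman rearrangement: after deprotonation of the free phenol, the ketone enolate formed at the methylene next to the acetal oxygen attacks the neighbouring aryl ester through a six-membered cyclic adduct and the aroyl group moves from oxygen to carbon; the new methine is racemic and enolisable and is lost as a stereocentre in the next step.

Step 12
Reactants: 19 1-[2,6-dihydroxy-4-methoxy-3,5-bis(3-methylbut-2-enyl)phenyl]-3-[4-methoxy-3-(methoxymethoxy)phenyl]-2-(methoxymethoxy)propane-1,3-dione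
Product: 21 3,5-dihydroxy-2-(3-hydroxy-4-methoxyphenyl)-7-methoxy-6,8-bis(3-methylbut-2-enyl)chromen-4-one, via bis-MOM flavone 20 (not isolated)
Conditions: HCl (ca. 1 M, from conc. aq. HCl), MeOH–THF, 45 °C, stopped as soon as 20 is consumed
Reagents that add atoms: none
Why: Acid-catalysed cyclodehydration of the 2-hydroxyaryl 1,3-diketone (hemiketal formation at the aroyl carbonyl, loss of water to the chromen-4-one) followed by solvolysis of both acetals in methanol; either phenol may close because ring A is symmetric, and the C5 hydroxyl of the product is chelated to the C4 carbonyl, which lowers its tendency to add to the C6 prenyl group under dilute acid.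

## Compound list

1 | pentane-2,4-dione | CC(=O)CC(C)=O | starting material
2 | 1-bromo-3-methylbut-2-ene | CC(C)=CCBr | starting material
3 | 3-(3-methylbut-2-enyl)pentane-2,4-dione | CC(=O)C(CC=C(C)C)C(C)=O | intermediate
4 | 3,5-dioxo-4-(3-methylbut-2-enyl)hexanoic acid (racemic, enolisable) | CC(=O)C(CC=C(C)C)C(=O)CC(=O)O | intermediate
5 | 4-hydroxy-6-methyl-5-(3-methylbut-2-enyl)pyran-2-one | Cc1oc(=O)cc(O)c1CC=C(C)C | intermediate
6 | 3-methylbut-2-enyl acetate | CC(=O)OCC=C(C)C | starting material
7 | 4-hydroxy-6-methyl-3,5-bis(3-methylbut-2-enyl)pyran-2-one | Cc1oc(=O)c(CC=C(C)C)c(O)c1CC=C(C)C | intermediate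
8 | 4-methoxy-6-methyl-3,5-bis(3-methylbut-2-enyl)pyran-2-one | COc1c(CC=C(C)C)c(C)oc(=O)c1CC=C(C)C | intermediate
9 | methyl glycolate | COC(=O)CO | starting material
10 | methyl 2-(methoxymethoxy)acetate | COCOCC(=O)OC | intermediate
11 | N-methoxy-2-(methoxymethoxy)-N-methylacetamide | COCOCC(=O)N(C)OC | intermediate
12 | 4-methoxy-6-[3-(methoxymethoxy)-2-oxopropyl]-3,5-bis(3-methylbut-2-enyl)pyran-2-one | COCOCC(=O)Cc1oc(=O)c(CC=C(C)C)c(OC)c1CC=C(C)C | intermediate
13 | methyl (2E)-3-methoxy-8-(methoxymethoxy)-2,4-bis(3-methylbut-2-enyl)-5,7-dioxooct-2-enoate (racemic at C4) | COC(=O)/C(CC=C(C)C)=C(/OC)C(CC=C(C)C)C(=O)CC(=O)COCOC | intermediate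
14 | 1-[2,6-dihydroxy-4-methoxy-3,5-bis(3-methylbut-2-enyl)phenyl]-2-(methoxymethoxy)ethanone | COCOCC(=O)c1c(O)c(CC=C(C)C)c(OC)c(CC=C(C)C)c1O | intermediate
15 | 3-hydroxy-4-methoxybenzoic acid (isovanillic acid) | COc1ccc(C(=O)O)cc1O | starting material
16 | methoxymethyl 4-methoxy-3-(methoxymethoxy)benzoate | COCOC(=O)c1ccc(OC)c(OCOC)c1 | intermediate
17 | 4-methoxy-3-(methoxymethoxy)benzoic acid | COCOc1cc(C(=O)O)ccc1OC | intermediate
18 | [3-hydroxy-5-methoxy-2-[2-(methoxymethoxy)acetyl]-4,6-bis(3-methylbut-2-enyl)phenyl] 4-methoxy-3-(methoxymethoxy)benzoate | COCOCC(=O)c1c(O)c(CC=C(C)C)c(OC)c(CC=C(C)C)c1OC(=O)c1ccc(OC)c(OCOC)c1 | intermediate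
19 | 1-[2,6-dihydroxy-4-methoxy-3,5-bis(3-methylbut-2-enyl)phenyl]-3-[4-methoxy-3-(methoxymethoxy)phenyl]-2-(methoxymethoxy)propane-1,3-dione (racemic, enolisable C2) | COCOC(C(=O)c1ccc(OC)c(OCOC)c1)C(=O)c1c(O)c(CC=C(C)C)c(OC)c(CC=C(C)C)c1O | intermediate
20 | 5-hydroxy-7-methoxy-3-(methoxymethoxy)-2-[4-methoxy-3-(methoxymethoxy)phenyl]-6,8-bis(3-methylbut-2-enyl)chromen-4-one | COCOc1cc(-c2oc3c(CC=C(C)C)c(OC)c(CC=C(C)C)c(O)c3c(=O)c2OCOC)ccc1OC | intermediate
21 | 3,5-dihydroxy-2-(3-hydroxy-4-methoxyphenyl)-7-methoxy-6,8-bis(3-methylbut-2-enyl)chromen-4-one | COc1ccc(-c2oc3c(CC=C(C)C)c(OC)c(CC=C(C)C)c(O)c3c(=O)c2O)cc1O | target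

## Step count and least certain steps

Total step count: 12. Longest linear sequence: 9 steps (steps 1, 2, 3, 4, 7, 8, 10, 11, 12). Steps 5 and 6 and step 9 are side branches.

**Step 8 (key step).** The most likely failure is slow or incomplete methanolysis of the lactone. The side-chain methylene of 12 is deprotonated first, and its charge is delocalised into the already electron-rich, 3,5-disubstituted pyrone, which lowers the electrophilicity of the lactone carbonyl. A second risk is retro-Claisen loss of the glycolyl unit from the opened β-diketone before it closes. The fallback separates ring opening from chain extension. It sets out from 8, whose methyl group is not acidic enough to be deprotonated by methoxide. Compound 8 would be opened with Mg(OMe)2 in methanol to methyl (2E)-3-methoxy-2,4-bis(3-methylbut-2-enyl)-5-oxohex-2-enoate (F1). The dianion of F1 (LiN(i-Pr)2, 2.2 equiv, THF, −78 °C) would be acylated at its terminal methyl carbon with 11. Quenching would give 13, where the fallback rejoins the route, and 13 would be closed to 14 under the conditions of step 8 without any lactone-opening event.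

**Step 3.** What may go wrong is O-alkylation in place of C-alkylation, attack at the substituted terminus of the allyl complex (reverse prenylation), or a second alkylation at C3. The nucleophile is ambident and the allyl fragment unsymmetrical. The fallback moves the second prenylation to the open-chain stage and sets out from 4. The crude acid would be esterified with TMSCHN2 to methyl 4-(3-methylbut-2-enyl)-3,5-dioxohexanoate (F2). F2 would be deprotonated twice with LiN(i-Pr)2 (2.2 equiv, THF) and alkylated with 2 at C2, the only enolate carbon that is still unsubstituted (C4 already bears a prenyl group and would have to become quaternary), to give methyl 2,4-bis(3-methylbut-2-enyl)-3,5-dioxohexanoate (F3). F3 would be lactonised with DBU in refluxing toluene, returning to 7.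

**Step 4.** What may go wrong is methylation on the lactone carbonyl oxygen, leading to the 2-methoxy-4-pyrone series, because the C4 oxygen of 7 is shielded by two prenyl groups. The fallback changes the order of events and sets out from 5. It would be methylated while C3 is still unsubstituted (Me2SO4, K2CO3, acetone) to 4-methoxy-6-methyl-5-(3-methylbut-2-enyl)pyran-2-one (F4). Kinetic lithiation of F4 at C3 with n-BuLi in THF at −78 °C, between the lactone carbonyl and the methoxy group, and alkylation with 2 would return to 8.

**Step 7.** What may go wrong is incomplete acylation at the hindered exocyclic carbon, with proton transfer from the α-methylene of 11 to the dienolate, or reaction of the dienolate at a ring carbon. The fallback replaces acylation by aldol addition and oxidation and sets out from 8 and 10. Ester 10 would be reduced with i-Bu2AlH at −78 °C to 2-(methoxymethoxy)acetaldehyde (F5). Lithiated 8 would add to F5 to give 6-[2-hydroxy-3-(methoxymethoxy)propyl]-4-methoxy-3,5-bis(3-methylbut-2-enyl)pyran-2-one (F6), a non-acidic adduct. F6 would be oxidised with Dess–Martin periodinane in buffered CH2Cl2, returning to 12.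

**Step 12.** What may go wrong is acid-catalysed addition of the C5 phenol or of methanol to a prenyl double bond (chroman formation or hydromethoxylation), competing with dehydration and acetal solvolysis when the medium is protic and warm for hours. The fallback uncouples the two events and moves the deprotection away from protic acid. It sets out from 19, which would be cyclised under buffered conditions (NaOAc, AcOH, 80 °C) and 20 isolated. The acetals of 20 would then be exchanged onto a thiol with ZnBr2 and n-PrSH in CH2Cl2 at 0 °C, returning to 21. This fallback makes no compound beyond those already listed (entry F0).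

## Further compounds

F1 | step 8 | methyl (2E)-3-methoxy-2,4-bis(3-methylbut-2-enyl)-5-oxohex-2-enoate (racemic at C4) | COC(=O)/C(CC=C(C)C)=C(/OC)C(CC=C(C)C)C(C)=O
F2 | step 3 | methyl 4-(3-methylbut-2-enyl)-3,5-dioxohexanoate (racemic, enolisable) | COC(=O)CC(=O)C(CC=C(C)C)C(C)=O
F3 | step 3 | methyl 2,4-bis(3-methylbut-2-enyl)-3,5-dioxohexanoate (mixture of enolisable diastereomers) | COC(=O)C(CC=C(C)C)C(=O)C(CC=C(C)C)C(C)=O
F4 | step 4 | 4-methoxy-6-methyl-5-(3-methylbut-2-enyl)pyran-2-one | COc1cc(=O)oc(C)c1CC=C(C)C
F5 | step 7 | 2-(methoxymethoxy)acetaldehyde | COCOCC=O
F6 | step 7 | 6-[2-hydroxy-3-(methoxymethoxy)propyl]-4-methoxy-3,5-bis(3-methylbut-2-enyl)pyran-2-one (racemic) | COCOCC(O)Cc1oc(=O)c(CC=C(C)C)c(OC)c1CC=C(C)C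
F0 | step 12 | none | none
A1 | alternative 1 | 4-methoxy-2-(methoxymethoxy)-6-[1-[4-methoxy-3-(methoxymethoxy)phenyl]-2-oxoethoxy]-3,5-bis(3-methylbut-2-enyl)benzaldehyde (racemic) | O=Cc1c(OCOC)c(CC=C(C)C)c(OC)c(CC=C(C)C)c1OC(C=O)c1ccc(OC)c(OCOC)c1
A2 | alternative 1 | 3-hydroxy-7-methoxy-5-(methoxymethoxy)-2-[4-methoxy-3-(methoxymethoxy)phenyl]-6,8-bis(3-methylbut-2-enyl)chroman-4-one (racemic, relative configuration not controlled) | O=C1c2c(OCOC)c(CC=C(C)C)c(OC)c(CC=C(C)C)c2OC(c2ccc(OC)c(OCOC)c2)C1O
A3 | alternative 2 | 3-isopropoxy-2-(3-methylbut-2-enyl)cyclobut-2-en-1-one | O=C1CC(OC(C)C)=C1CC=C(C)C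
A4 | alternative 2 | 1-methoxy-5-methylhex-4-en-1-yne | COC#CCC=C(C)C
A5 | alternative 2 | 5-isopropoxy-3-methoxy-2,4-bis(3-methylbut-2-enyl)phenol | COc1c(CC=C(C)C)c(O)cc(OC(C)C)c1CC=C(C)C
A6 | alternative 3 | 2-iodo-5-methoxy-4,6-bis(3-methylbut-2-enyl)benzene-1,3-diol | COc1c(CC=C(C)C)c(O)c(I)c(O)c1CC=C(C)C
A7 | alternative 3 | 4-ethynyl-1-methoxy-2-(methoxymethoxy)benzene | C#Cc1ccc(OC)c(OCOC)c1
A8 | alternative 3 | 5-hydroxy-7-methoxy-2-[4-methoxy-3-(methoxymethoxy)phenyl]-6,8-bis(3-methylbut-2-enyl)chromen-4-one | COCOc1cc(-c2cc(=O)c3c(O)c(CC=C(C)C)c(OC)c(CC=C(C)C)c3o2)ccc1OC
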